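## The problem

allo-Pertusaric acid (**14**) is a single, unfused γ-butyrolactone, O1–C2(=O)–C3(=CH2)–C4(CO2H)–C5, whose C5 carries an unbranched 14-oxopentadecyl chain. This lactone numbering is used in all discussion; in the systematic oxolane names C4 and C5 appear as C3 and C2. The skeleton is a straight C16 chain (C5 plus fifteen chain carbons) bearing a four-carbon succinate unit (C2, C3, C4 and the carboxyl carbon) and one methylene carbon, so the difficulty lies in the ring and not in the chain. C4 and C5 are the only stereocentres, both S, with carboxyl and chain cis, the less stable arrangement. Being adjacent, either can direct the other, whereas the methyl ketone thirteen methylene groups away can neither exert nor receive stereochemical influence. Once the α-methylene lactone (a Michael acceptor) is in place, C4–H is activated by the carboxyl and by the enoate, and base would give the trans acid or the endocyclic butenolide. The methylene must therefore arrive late under buffered conditions, and the remote ketone, which would compete in hydride reduction, enolization and carboxylation, must stay masked to the end. The enabling feature is that C4 lies between C5 and its own carboxyl: with C5 as a ketone, C4 is the labile α-carbon of a β-keto ester, so one reduction at C5 can fix both centres. The second carboxyl of the succinate unit (the future C2) then sits where the new C5 hydroxyl can close the ring.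

## Retrosynthesis

**Unmasking (14 to 13).** The last operation is hydrolysis of a dioxolane, so only the two ketal C–O bonds are cut. Carrying the free methyl ketone instead would fail twice: the reductase of the key step reduces methyl ketones, and the magnesium carbonate reagent used for methylenation carboxylates them. Precursor **13** differs from **14** only in the ketal. The forward step needs dilute acid, which the methylene lactone and the cis acid tolerate, and no base.

**Methylene (13 to 10).** The exocyclic C3=CH2 bond is cut next, removing the one-carbon unit from C3. This frees every earlier intermediate from the Michael acceptor and from the doubly activated C4–H. In the forward direction acid **10** is carboxylated at C3 to the malonic half-acid **11**, which undergoes Mannich reaction to **12** and then decarboxylative loss of the amine. This is preferred to enolate chemistry on an ester because in **10** the C4 carboxyl is a carboxylate under the reaction conditions, making C4–H the least acidic α-hydrogen. The forward reaction must leave C4 unchanged at the temperature of the carboxylation.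

**Ring (10 to 9 to 8).** The methyl ester of **9** is cleaved to reach **10**, and the lactone O1–C2 bond of **9** is cut to the open-chain hydroxy diester **8**. Cutting O1–C2 rather than a ring C–C bond keeps all carbons in one chain and leaves no regiochemical choice: the C5 hydroxyl reaches the distal ester through a five-membered transition state and the proximal one only through a four-membered one. Precursor **8** is acyclic with both stereocentres in place. The closure must be run under acid and the ester cleavage near neutrality, so that the cis C4 centre, α to an ester in **9**, is not enolized.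

**Stereocentres (8 to 7).** The C5–H bond is cut. This takes C5 to the ketone level and makes C4 the stereolabile α-carbon of β-keto diester **7**; both stereocentres disappear in one step and **7** can be made racemic. The neighbouring cuts are weaker: a C4–C5 aldol disconnection to aldehyde **5** would need an anti-selective succinate aldol under stoichiometric chiral control, and a stepwise approach sets the two centres in separate operations. The forward reaction must be a reduction selective for one carbonyl face and one C4 epimer while the other epimer racemizes, a dynamic kinetic resolution, for which a ketoreductase is chosen.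

**Succinate unit (7 to 5 and 6).** The C4–C5 bond of **7** is cut between the acyl carbon and the succinate, giving aldehyde **5** as an acyl anion equivalent and dimethyl fumarate (**6**) as acceptor. Compared with enolate alkylation (cutting C3–C4), this delivers all four carbons of the C2–C3–C4–CO2H unit in one catalytic, redox-neutral step from a bulk chemical. The forward Stetter addition only has to favour conjugate addition over acyloin formation. It creates C4 without control, which is what the next step requires.

**Chain (5 to 4 to 3 to 1).** Aldehyde **5** is traced through alcohol **4** and hydroxy ketone **3** to 15-pentadecanolide (**1**); the only C–C cut is the bond between the ketone carbon and its methyl group. The macrolide is preferred to chain coupling because its fifteen carbons plus one methyl are exactly C5 and the side chain, and its two ends are already differentiated: the acyl carbon becomes the methyl ketone and the alkoxy carbon becomes C5. The forward steps need a single methyl addition to the lactone carbonyl, secured by passing through Weinreb amide **2**, then ketalization and a non-acidic oxidation.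

## Roads not taken

**Alternative 1:** The cut removes C2 with the O1–C2 and C2–C3 bonds. Lactone **A2** would form from the syn homopropargylic alcohol **A1** by cyclocarbonylation with PdCl2, SnCl2, PPh3 and CO, which joins the C5 hydroxyl, CO and the terminal alkyne.
- Merits: ring and exocyclic methylene are made together under nearly neutral conditions, so the late carboxylation and Mannich sequence on a cis acid (step 8 here) is avoided. In this respect the road is better than the chosen plan.
- Weak points: **A1** must bring both stereocentres from a separate asymmetric synthesis, for example addition of a chiral allenylmetal reagent to aldehyde **5**. The C4 carboxyl arrives as a silylated hydroxymethyl group and has to be oxidized after the methylene lactone exists, through an aldehyde whose C4–H is activated by both the formyl group and the enoate. The freed primary alcohol of desilylated **A2** can also attack C2 and translactonize to an isomeric five-membered lactone.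
- Against it the chosen plan sets a carboxyl at its final oxidation level from the start, both centres from one catalytic step on a racemate, and a shorter sequence.

**Alternative 2:** The cut is the C1'–C2' bond of the side chain. Lactone **A6** would arise by Li2CuCl4-catalysed coupling of the primary triflate **A4**, derived from natural isocitric acid lactone **A3**, with the chain Grignard reagent **A5**.
- Merits: the cis relationship is bought from the chiral pool, so no selectivity has to be found by screening; this stereochemical certainty is better than the chosen plan. The benzyl ester of **A6** would be removed by hydrogenolysis, gentler than the ester cleavage of step 7.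
- Weak points: the two carboxyls of **A3** must be differentiated over several steps (one reduced, one benzylated). **A4** carries an ester-activated C4–H next to the triflate-bearing carbon, so a basic carbon nucleophile can cause epimerization or intramolecular displacement to a cyclopropane. The Grignard reagent must also spare a lactone and an ester. **A5** needs its own multistep synthesis, and the endgame is the same as steps 8 and 9.
- Against it the chosen plan sets a shorter linear route from two bulk chemicals and no organometallic reagent in the presence of the lactone.

**Alternative 3:** The cut is the bond from C4 to its carboxyl carbon, carried as CH2NO2. Acrylate **A8** would form from Baylis–Hillman carbonate **A7** (both C4 epimers) by (DHQ)2PHAL- or (DHQD)2PHAL-catalysed substitution (using the pseudoenantiomer that gives the drawn C4 configuration) through a common allylammonium ion, with nitromethane anion attacking C4 in an SN2' step.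
- Merits: catalytic and stereoconvergent at C4, and C3=CH2 is present from the start, so no late methylenation is needed. That early, non-basic origin of the methylene is better than the chosen plan.
- Weak points: C5 is not set by this step and must come from an enantiopure α-silyloxy aldehyde, which adds steps and must survive a slow Baylis–Hillman reaction. The catalyst must control C4 next to a bulky existing centre, with a matched and a mismatched pairing, on an α-branched alkyl carbonate, a poorly reactive substrate type. The nitromethyl group must later be oxidized to the acid in the presence of the acrylate or methylene lactone.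
- Against it the chosen plan sets one catalyst controlling both centres in a single step, no preformed C5 centre, and a carboxyl that needs no oxidation-level change.

Key step: step 5

Assumption: a ketoreductase with the required anti (4S,5S) selectivity is taken to be obtainable from a commercial screening panel, as is usual for α-substituted β-keto esters; its identity is left to screening.

## Route

Step 1
Reactants: 1 15-pentadecanolide
Product: 3 16-hydroxyhexadecan-2-one, via hydroxy Weinreb amide 2 (not isolated)
Conditions: MeNH(OMe)·HCl, iPrMgCl, THF, −20 to 0 °C; then MeMgBr, 0 °C to rt; aq. NH4Cl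
Reagents that add atoms: methylmagnesium bromide, C[Mg]Br; N,O-dimethylhydroxylamine hydrochloride, CNOC.Cl (its atoms stay only in intermediate 2)
Why: Chloromagnesium N-methoxy-N-methylamide, made in the flask, opens the macrolide to the alkoxide of Weinreb amide 2, and MeMgBr then adds once because the magnesium chelate holds the tetrahedral adduct until work-up (Weinreb ketone synthesis); iPrMgCl serves as base because it does not attack the lactone at −20 °C.

Step 2
Reactants: 3 16-hydroxyhexadecan-2-one
Product: 4 14-(2-methyl-1,3-dioxolan-2-yl)tetradecan-1-ol
Conditions: HOCH2CH2OH, TsOH·H2O (cat.), benzene, reflux, Dean–Stark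
Reagents that add atoms: ethylene glycol, OCCO
Why: Acid-catalysed ketalization driven by azeotropic removal of water; the primary hydroxyl is unaffected, and the dioxolane shields the methyl ketone from the enzyme in step 5 and from carboxylation in step 8.

Step 3
Reactants: 4 14-(2-methyl-1,3-dioxolan-2-yl)tetradecan-1-ol
Product: 5 14-(2-methyl-1,3-dioxolan-2-yl)tetradecanal
Conditions: (COCl)2, DMSO, CH2Cl2, −78 °C; Et3N, −78 °C to rt
Reagents that add atoms: none
Why: Swern oxidation stops at the aldehyde and ends under basic conditions, so the acid-labile dioxolane is not at risk.

Step 4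
Reactants: 5 14-(2-methyl-1,3-dioxolan-2-yl)tetradecanal; 6 dimethyl fumarate
Product: 7 dimethyl 2-[14-(2-methyl-1,3-dioxolan-2-yl)tetradecanoyl]butanedioate (racemic)
Conditions: 3-benzyl-5-(2-hydroxyethyl)-4-methylthiazolium chloride (20 mol%), Et3N, DMF, 70 °C
Reagents that add atoms: none
Why: Stetter reaction: the thiazol-2-ylidene adds to 5, the resulting Breslow intermediate adds 1,4 to the fumarate and the catalyst is released; acyloin formation is reversible whereas the conjugate addition is not, and the new C4 centre is deliberately formed without control.

Step 5
Reactants: 7 dimethyl 2-[14-(2-methyl-1,3-dioxolan-2-yl)tetradecanoyl]butanedioate (racemic)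
Product: 8 dimethyl (2S)-2-[(1S)-1-hydroxy-14-(2-methyl-1,3-dioxolan-2-yl)tetradecyl]butanedioate
Conditions: NADPH-dependent ketoreductase (anti-(S,S)-selective panel enzyme), NADP+ (cat.), iPrOH (20% v/v), 0.1 M potassium phosphate pH 7.0, MgSO4 (1 mM), 30 °C
Reagents that add atoms: none
Why: The enzyme binds one C4 enantiomer of 7 next to NADPH and delivers the dihydronicotinamide hydride to one face of the C5 carbonyl while an active-site acid protonates the oxygen; isopropanol, oxidized by the same enzyme to acetone, regenerates NADPH. The closest known reaction type is the ketoreductase dynamic kinetic resolution of α-substituted β-keto esters. No ring is closed and no skeletal bond is formed; only the C5–H bond is made. C5 is set by the enzyme, which dictates the carbonyl face that receives hydride. C4 is set by the enzyme's preference for one enantiomer of 7 together with racemization of the other through the β-keto ester enol at pH 7, so that the whole racemate drains into one diastereomer; in 8 the C4–H is no longer activated by a ketone and stays fixed. The step needs enantioselection and anti diastereoselection for the (2S,1'S) isomer, the one that closes to the cis lactone; this is secured by the choice of enzyme, while the substrate supplies fast C4 epimerization, a dioxolane in place of the second ketone and esters that the reductase leaves alone. Material that lactonizes to 9 in the buffer is carried into step 6 and is not lost.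

Step 6
Reactants: 8 dimethyl (2S)-2-[(1S)-1-hydroxy-14-(2-methyl-1,3-dioxolan-2-yl)tetradecyl]butanedioate
Product: 9 methyl (2S,3S)-2-[13-(2-methyl-1,3-dioxolan-2-yl)tridecyl]-5-oxooxolane-3-carboxylate
Conditions: PPTS (cat.), toluene, 60 °C
Reagents that add atoms: none
Why: Acid-catalysed lactonization: the C5 hydroxyl attacks the distal ester (5-exo-trig) with loss of methanol, the proximal ester being able to give only a β-lactone; without base the cis C4 centre is not enolized, and both stereocentres are carried over unchanged.

Step 7
Reactants: 9 methyl (2S,3S)-2-[13-(2-methyl-1,3-dioxolan-2-yl)tridecyl]-5-oxooxolane-3-carboxylate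
Product: 10 (2S,3S)-2-[13-(2-methyl-1,3-dioxolan-2-yl)tridecyl]-5-oxooxolane-3-carboxylic acid
Conditions: Me3SnOH, ClCH2CH2Cl, 70 °C; brief wash with cold 5% aq. KHSO4
Reagents that add atoms: trimethyltin hydroxide, C[Sn](C)(C)O (supplies the hydroxyl oxygen of the acid)
Why: Me3SnOH cleaves methyl esters by tin-assisted delivery of hydroxide under nearly neutral conditions, which avoids the C4 enolization that aqueous hydroxide would cause in the cis ester; a lactone that opened would close again on the acidic wash, since only the γ-lactone can form.

Step 8
Reactants: 10 (2S,3S)-2-[13-(2-methyl-1,3-dioxolan-2-yl)tridecyl]-5-oxooxolane-3-carboxylic acid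
Product: 13 (2S,3S)-4-methylidene-2-[13-(2-methyl-1,3-dioxolan-2-yl)tridecyl]-5-oxooxolane-3-carboxylic acid, via carboxylated lactone diacid 11 (not isolated), via Mannich base 12 (not isolated)
Conditions: MeOMgOCO2Me (2 M in DMF), 130 °C; ice-cold 1 M HCl, rapid Et2O extraction; then 37% aq. HCHO, PhNHMe, NaOAc, AcOH, rt
Reagents that add atoms: formaldehyde, C=O; methoxymagnesium methyl carbonate, COC(=O)O[Mg]OC (its CO2 unit stays only in 11 and 12); N-methylaniline, CNc1ccccc1 (stays only in 12)
Why: Stiles carboxylation places a carboxyl on the lactone α-carbon C3 as a magnesium chelate, while C4, next to a carboxylate, is not deprotonated; the malonic half-acid 11 then undergoes Mannich reaction with the iminium ion from HCHO and PhNHMe to give 12, which loses CO2 and the amine in a decarboxylative elimination under acetate buffer to form the exocyclic alkene, leaving C4 and C5 unchanged.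

Step 9
Reactants: 13 (2S,3S)-4-methylidene-2-[13-(2-methyl-1,3-dioxolan-2-yl)tridecyl]-5-oxooxolane-3-carboxylic acid
Product: 14 allo-pertusaric acid, (2S,3S)-4-methylidene-5-oxo-2-(14-oxopentadecyl)oxolane-3-carboxylic acid
Conditions: 2 M aq. HCl, THF, rt
Reagents that add atoms: water, O
Why: Acid-catalysed hydrolysis of the dioxolane; the α-methylene lactone and the cis C4 centre are stable to dilute acid at room temperature, and base, which would move the double bond into the ring, is avoided.

## Compound list

1 | 15-pentadecanolide (oxacyclohexadecan-2-one) | O=C1CCCCCCCCCCCCCCO1 | starting material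
2 | 15-hydroxy-N-methoxy-N-methylpentadecanamide (present as its magnesium alkoxide) | CON(C)C(=O)CCCCCCCCCCCCCCO | intermediate (not isolated)
3 | 16-hydroxyhexadecan-2-one | CC(=O)CCCCCCCCCCCCCCO | intermediate
4 | 14-(2-methyl-1,3-dioxolan-2-yl)tetradecan-1-ol | CC1(CCCCCCCCCCCCCCO)OCCO1 | intermediate
5 | 14-(2-methyl-1,3-dioxolan-2-yl)tetradecanal | CC1(CCCCCCCCCCCCCC=O)OCCO1 | intermediate
6 | dimethyl fumarate | COC(=O)/C=C/C(=O)OC | starting material
7 | dimethyl 2-[14-(2-methyl-1,3-dioxolan-2-yl)tetradecanoyl]butanedioate (racemic) | COC(=O)CC(C(=O)OC)C(=O)CCCCCCCCCCCCCC1(C)OCCO1 | intermediate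
8 | dimethyl (2S)-2-[(1S)-1-hydroxy-14-(2-methyl-1,3-dioxolan-2-yl)tetradecyl]butanedioate | COC(=O)C[C@H](C(=O)OC)[C@@H](O)CCCCCCCCCCCCCC1(C)OCCO1 | intermediate
9 | methyl (2S,3S)-2-[13-(2-methyl-1,3-dioxolan-2-yl)tridecyl]-5-oxooxolane-3-carboxylate | C1C(=O)O[C@@H](CCCCCCCCCCCCCC2(C)OCCO2)[C@H]1C(=O)OC | intermediate
10 | (2S,3S)-2-[13-(2-methyl-1,3-dioxolan-2-yl)tridecyl]-5-oxooxolane-3-carboxylic acid | C1C(=O)O[C@@H](CCCCCCCCCCCCCC2(C)OCCO2)[C@H]1C(=O)O | intermediate
11 | (2S,3S)-2-[13-(2-methyl-1,3-dioxolan-2-yl)tridecyl]-5-oxooxolane-3,4-dicarboxylic acid (C4 epimers; magnesium chelate in the flask) | OC(=O)C1C(=O)O[C@@H](CCCCCCCCCCCCCC2(C)OCCO2)[C@H]1C(=O)O | intermediate (not isolated)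
12 | (2S,3S)-4-{[methyl(phenyl)amino]methyl}-2-[13-(2-methyl-1,3-dioxolan-2-yl)tridecyl]-5-oxooxolane-3,4-dicarboxylic acid (C4 epimers) | CN(CC1(C(=O)O)C(=O)O[C@@H](CCCCCCCCCCCCCC2(C)OCCO2)[C@H]1C(=O)O)c1ccccc1 | intermediate (not isolated)
13 | (2S,3S)-4-methylidene-2-[13-(2-methyl-1,3-dioxolan-2-yl)tridecyl]-5-oxooxolane-3-carboxylic acid | C=C1C(=O)O[C@@H](CCCCCCCCCCCCCC2(C)OCCO2)[C@H]1C(=O)O | intermediate
14 | allo-pertusaric acid, (2S,3S)-4-methylidene-5-oxo-2-(14-oxopentadecyl)oxolane-3-carboxylic acid | C=C1C(=O)O[C@@H](CCCCCCCCCCCCCC(C)=O)[C@H]1C(=O)O | target

## Step count and risks

Total step count: 9. Longest linear sequence: 9 steps, from 1 to 14 (6 is purchased).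

The least certain steps, in route order:

**Step 4 (Stetter addition).** The Breslow intermediate of an aliphatic aldehyde may be diverted into acyloin self-condensation, the carbene may be consumed by addition to the fumarate, or the acidic product may add to a second fumarate, so conversion to 7 may stall. The fallback builds the succinate by enolate alkylation instead of acyl-anion addition. It sets out from 5: Roskamp homologation with methyl diazoacetate and catalytic SnCl2 in CH2Cl2 should give the β-keto ester methyl 16-(2-methyl-1,3-dioxolan-2-yl)-3-oxohexadecanoate F1. C-Alkylation of F1 with methyl bromoacetate (K2CO3, acetone) comes back to the route at 7.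

**Step 5 (key step).** The lipophilic C14 chain may keep the substrate out of the aqueous phase or out of the active site, so turnover is slow. Reduction may also outrun C4 racemization, so the slow-reacting enantiomer is reduced with poor diastereoselection. An esterase impurity in the enzyme preparation may hydrolyse an ester. The fallback replaces simultaneous control by sequential control. It sets out from 5 and passes through methyl 16-(2-methyl-1,3-dioxolan-2-yl)-3-oxohexadecanoate F1, made as described for step 4. Asymmetric hydrogenation of F1 with RuCl2[(S)-BINAP] and H2 in methanol should give methyl (3S)-3-hydroxy-16-(2-methyl-1,3-dioxolan-2-yl)hexadecanoate F2, setting C5 by catalyst control. Fráter–Seebach alkylation of the dianion of F2 (LDA, 2.2 equiv, THF, −78 to −20 °C, then allyl bromide) should give the anti product methyl (2S,3S)-3-hydroxy-16-(2-methyl-1,3-dioxolan-2-yl)-2-(prop-2-en-1-yl)hexadecanoate F3, setting C4 by induction from the alkoxide-bearing centre. Ozonolysis of F3 (O3, CH2Cl2, −78 °C; Me2S) should give the lactol methyl (2S,3S)-5-hydroxy-2-[13-(2-methyl-1,3-dioxolan-2-yl)tridecyl]oxolane-3-carboxylate F4. Oxidation of F4 with catalytic Pr4N[RuO4] and N-methylmorpholine N-oxide comes back to the route at 9.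

**Step 7 (ester cleavage).** Enolization at C4 during the cleavage would erode the cis acid towards trans, and the ester cis to the long chain may react slowly. An over-long acidic wash would strip the dioxolane, which step 8 cannot tolerate. The fallback hydrolyses before the ring is closed, so that base meets C4 only in an unstrained acyclic compound and next to a carboxylate. It sets out from 8: LiOH in THF/water at 0 °C, then acidification to pH 4 with citric acid, should give (2S)-2-[(1S)-1-hydroxy-14-(2-methyl-1,3-dioxolan-2-yl)tetradecyl]butanedioic acid F5. Warming F5 in toluene with catalytic PPTS closes the γ-lactone and comes back to the route at 10.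

**Step 8 (carboxylation and methylenation).** At 130 °C under basic magnesium methoxide and carbonate the cis acid may epimerize at C4. The carboxylated intermediate may also lose CO2 again during the acidic work-up before it meets the iminium ion, returning 10. Partial loss of the dioxolane in the acidic stages is tolerable, since step 9 removes it anyway. The fallback works at low temperature through a dianion. It sets out from 10: LiHMDS (2.2 equiv, THF, −78 °C) forms the carboxylate–C3 enolate, and Eschenmoser's salt (CH2=NMe2+ I−) should give (2S,3S)-4-[(dimethylamino)methyl]-2-[13-(2-methyl-1,3-dioxolan-2-yl)tridecyl]-5-oxooxolane-3-carboxylic acid F6. Quaternization of F6 with MeI should give 1-[(4S,5S)-4-carboxy-5-[13-(2-methyl-1,3-dioxolan-2-yl)tridecyl]-2-oxooxolan-3-yl]-N,N,N-trimethylmethanaminium iodide F7. Elimination from F7 with aqueous NaHCO3 comes back to the route at 13.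

## Further compounds

F1 | step 4 | methyl 16-(2-methyl-1,3-dioxolan-2-yl)-3-oxohexadecanoate | COC(=O)CC(=O)CCCCCCCCCCCCCC1(C)OCCO1
F2 | step 5 | methyl (3S)-3-hydroxy-16-(2-methyl-1,3-dioxolan-2-yl)hexadecanoate | COC(=O)C[C@@H](O)CCCCCCCCCCCCCC1(C)OCCO1
F3 | step 5 | methyl (2S,3S)-3-hydroxy-16-(2-methyl-1,3-dioxolan-2-yl)-2-(prop-2-en-1-yl)hexadecanoate | C=CC[C@H](C(=O)OC)[C@@H](O)CCCCCCCCCCCCCC1(C)OCCO1
F4 | step 5 | methyl (2S,3S)-5-hydroxy-2-[13-(2-methyl-1,3-dioxolan-2-yl)tridecyl]oxolane-3-carboxylate (anomer mixture) | C1C(O)O[C@@H](CCCCCCCCCCCCCC2(C)OCCO2)[C@H]1C(=O)OC
F5 | step 7 | (2S)-2-[(1S)-1-hydroxy-14-(2-methyl-1,3-dioxolan-2-yl)tetradecyl]butanedioic acid | OC(=O)C[C@H](C(=O)O)[C@@H](O)CCCCCCCCCCCCCC1(C)OCCO1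
F6 | step 8 | (2S,3S)-4-[(dimethylamino)methyl]-2-[13-(2-methyl-1,3-dioxolan-2-yl)tridecyl]-5-oxooxolane-3-carboxylic acid (C4 epimers) | CN(C)CC1C(=O)O[C@@H](CCCCCCCCCCCCCC2(C)OCCO2)[C@H]1C(=O)O
F7 | step 8 | 1-[(4S,5S)-4-carboxy-5-[13-(2-methyl-1,3-dioxolan-2-yl)tridecyl]-2-oxooxolan-3-yl]-N,N,N-trimethylmethanaminium iodide | C[N+](C)(C)CC1C(=O)O[C@@H](CCCCCCCCCCCCCC2(C)OCCO2)[C@H]1C(=O)O.[I-]
A1 | alternative 1 | (3R,4S)-3-{[(tert-butyldimethylsilyl)oxy]methyl}-17-(2-methyl-1,3-dioxolan-2-yl)heptadec-1-yn-4-ol | C#C[C@H](CO[Si](C)(C)C(C)(C)C)[C@@H](O)CCCCCCCCCCCCCC1(C)OCCO1
A2 | alternative 1 | (4R,5S)-4-{[(tert-butyldimethylsilyl)oxy]methyl}-3-methylidene-5-[13-(2-methyl-1,3-dioxolan-2-yl)tridecyl]oxolan-2-one | C=C1C(=O)O[C@@H](CCCCCCCCCCCCCC2(C)OCCO2)[C@H]1CO[Si](C)(C)C(C)(C)C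
A3 | alternative 2 | (2R,3S)-5-oxooxolane-2,3-dicarboxylic acid (isocitric acid lactone) | C1C(=O)O[C@@H](C(=O)O)[C@H]1C(=O)O
A4 | alternative 2 | benzyl (2R,3S)-5-oxo-2-{[(trifluoromethanesulfonyl)oxy]methyl}oxolane-3-carboxylate | C1C(=O)O[C@@H](COS(=O)(=O)C(F)(F)F)[C@H]1C(=O)OCc1ccccc1
A5 | alternative 2 | bromo[12-(2-methyl-1,3-dioxolan-2-yl)dodecyl]magnesium | CC1(CCCCCCCCCCCC[Mg]Br)OCCO1
A6 | alternative 2 | benzyl (2S,3S)-2-[13-(2-methyl-1,3-dioxolan-2-yl)tridecyl]-5-oxooxolane-3-carboxylate | C1C(=O)O[C@@H](CCCCCCCCCCCCCC2(C)OCCO2)[C@H]1C(=O)OCc1ccccc1
A7 | alternative 3 | methyl 2-[(2S)-1-[(tert-butoxycarbonyl)oxy]-2-[(tert-butyldimethylsilyl)oxy]-15-(2-methyl-1,3-dioxolan-2-yl)pentadecyl]prop-2-enoate (both C1 epimers) | C=C(C(=O)OC)C(OC(=O)OC(C)(C)C)[C@@H](O[Si](C)(C)C(C)(C)C)CCCCCCCCCCCCCC1(C)OCCO1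
A8 | alternative 3 | methyl 2-[(2R,3S)-3-[(tert-butyldimethylsilyl)oxy]-16-(2-methyl-1,3-dioxolan-2-yl)-1-nitrohexadecan-2-yl]prop-2-enoate | C=C(C(=O)OC)[C@H](C[N+](=O)[O-])[C@@H](O[Si](C)(C)C(C)(C)C)CCCCCCCCCCCCCC1(C)OCCO1
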